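**Retrosynthetic overview**

- Rings A (3-methoxyphenyl) and C (4-hydroxyphenyl) are bought; ring B, the tetrasubstituted ring, is the only ring built.
- Enabling feature: the two oxygens of ring B (C3–OH, C5–OMe) are meta to C1, the carbon that carries the CH2CH2 bridge. Ring B plus the bridge CH2 bound to it is therefore a folded heptane-2,4,6-trione. In its masked form, 2,6-dimethyl-4-pyrone 1, that bridge carbon is a C-methyl group made acidic through C2=C3–C4=O.
- Key disconnection: the CH2–CH2 bond of the bridge, made by alkylating the lateral carbanion of 1 with 3-methoxybenzyl bromide 2. Hydroxide in the same flask unmasks the triketone and folds it by aldol condensation into ring B.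
- The 4-hydroxybenzyl group and the OH/OMe difference then follow from the symmetry of ring B: reduction to the cyclohexane-1,3-dione (C2 is its only nucleophilic carbon), reductive benzylation, and iodine/methanol re-aromatisation, which turns one of two equivalent carbonyls into OMe and the other into OH.

Key step: step 1

Assumptions: 1, 2 and 4-hydroxybenzaldehyde are commercial. Diones 8 and 11 are drawn as diketo tautomers although they exist largely as enols. Compound 12 is racemic, and no configuration needs control because the target has no stereocentre.

**Step 1**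
Reactants: 1 2,6-dimethyl-4H-pyran-4-one; 2 3-methoxybenzyl bromide
Product: 7 5-[2-(3-methoxyphenyl)ethyl]benzene-1,3-diol, via lithium dienolate 3 (not isolated), via alkylated pyrone 4 (not isolated), via triketone 5 (not isolated), via aldol adduct 6 (not isolated)
Conditions: LDA (1.1 equiv), 1 (1.2 equiv), THF, −78 °C; 2 (1.0 equiv), −78 to 0 °C; then 4 M aq. KOH, 90 °C (THF distilled off); aq. HCl to pH 3
Reagents that add atoms: water (as aqueous KOH), O; ring opening adds one oxygen and the later dehydration removes one, so this oxygen can end up as a phenol oxygen of ring B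
Why: LDA removes a proton from a C-methyl group of 1, acidified through C2=C3–C4=O, and dienolate 3 attacks the benzylic bromide 2 with its exocyclic carbon in an SN2 step that forms the CH2–CH2 bond and gives 4 (lateral alkylation of a 2-methyl-4-pyrone, a known reaction type). Hot aqueous hydroxide then adds to C2 or C6 of the pyrone, the ring opens to the enolate of triketone 5, and the terminal methyl carbon attacks the ketone next to the bridge in a 6-(enolendo)-exo-trig aldol closure to 6; loss of water and enolisation give resorcinol 7, which is the known base-induced conversion of 2,6-dimethyl-4-pyrone and of 2,4,6-triketones into orcinol-type resorcinols and the laboratory counterpart of polyketide folding. No stereocentre is formed, and 7 is an isomer of 4, so aromatisation drives the second stage. The first selectivity needed is monoalkylation at carbon, which a slight excess of 1, low temperature and the soft benzylic electrophile should secure. The second is closure through the methyl terminus and not through the bridge CH2 (which would attack the acetyl carbonyl); it should be favoured because the methyl group is the less hindered and kinetically more acidic position and leads to the less crowded 1,3,5-substituted ring.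

**Step 2**
Reactants: 7 5-[2-(3-methoxyphenyl)ethyl]benzene-1,3-diol
Product: 8 5-[2-(3-methoxyphenyl)ethyl]cyclohexane-1,3-dione
Conditions: H2 (5 atm), 10% Pd/C, NaOH (1.1 equiv), H2O–i-PrOH, 50 °C; then aq. HCl
Reagents that add atoms: none
Why: Partial hydrogenation of a resorcinol as its monoanion: the phenolate reacts through its keto tautomer and takes up one equivalent of H2, the resulting dione enolate resists further reduction, and the anisole ring A is not hydrogenated on Pd under these conditions; no stable stereocentre results.

**Step 3**
Reactants: 8 5-[2-(3-methoxyphenyl)ethyl]cyclohexane-1,3-dione; 9 4-hydroxybenzaldehyde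
Product: 11 2-[(4-hydroxyphenyl)methyl]-5-[2-(3-methoxyphenyl)ethyl]cyclohexane-1,3-dione, via benzylidene dione 10 (not isolated)
Conditions: Hantzsch ester (diethyl 2,6-dimethyl-1,4-dihydropyridine-3,5-dicarboxylate, 1.1 equiv), L-proline (20 mol %), EtOH, 25 °C
Reagents that add atoms: none
Why: Three-component reductive alkylation (proline-catalysed Knoevenagel condensation, then transfer hydrogenation of benzylidene dione 10 by the Hantzsch ester): C2 is the only nucleophilic carbon of 8, so the benzyl group enters between the two oxygens without protection of the phenol, and C2 stays epimerisable so no configuration needs control.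

**Step 4**
Reactants: 11 2-[(4-hydroxyphenyl)methyl]-5-[2-(3-methoxyphenyl)ethyl]cyclohexane-1,3-dione
Product: 13 2-[(4-hydroxyphenyl)methyl]-3-methoxy-5-[2-(3-methoxyphenyl)ethyl]phenol (IN0509), via methyl enol ether 12 (not isolated)
Conditions: I2 (2.2 equiv), MeOH, reflux; aq. Na2S2O3
Reagents that add atoms: methanol, CO
Why: Iodine–methanol oxidative aromatisation of a cyclohexane-1,3-dione to a 3-methoxyphenol: HI formed in situ catalyses enol ether formation, the two carbonyls of 11 are equivalent so either gives the same vinylogous ester 12, and iodine dehydrogenates 12 (formally α′-iodination, loss of HI, enolisation) to the phenol, which sets OH apart from OMe in one step and removes the stereocentre of 12.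

**Compound list**

1 | 2,6-dimethyl-4H-pyran-4-one | Cc1cc(=O)cc(C)o1 | starting material
2 | 1-(bromomethyl)-3-methoxybenzene (3-methoxybenzyl bromide) | COc1cccc(CBr)c1 | starting material
3 | lithium 2-methyl-6-methylidene-6H-pyran-4-olate (lateral dienolate of 1) | C=C1C=C(O[Li])C=C(C)O1 | intermediate
4 | 2-[2-(3-methoxyphenyl)ethyl]-6-methyl-4H-pyran-4-one | COc1cccc(CCc2cc(=O)cc(C)o2)c1 | intermediate
5 | 8-(3-methoxyphenyl)octane-2,4,6-trione (present as its enolate) | COc1cccc(CCC(=O)CC(=O)CC(C)=O)c1 | intermediate
6 | 5-hydroxy-5-[2-(3-methoxyphenyl)ethyl]cyclohexane-1,3-dione (achiral aldol adduct) | COc1cccc(CCC2(O)CC(=O)CC(=O)C2)c1 | intermediate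
7 | 5-[2-(3-methoxyphenyl)ethyl]benzene-1,3-diol | COc1cccc(CCc2cc(O)cc(O)c2)c1 | intermediate
8 | 5-[2-(3-methoxyphenyl)ethyl]cyclohexane-1,3-dione (diketo form drawn) | COc1cccc(CCC2CC(=O)CC(=O)C2)c1 | intermediate
9 | 4-hydroxybenzaldehyde | O=Cc1ccc(O)cc1 | starting material
10 | 2-[(4-hydroxyphenyl)methylidene]-5-[2-(3-methoxyphenyl)ethyl]cyclohexane-1,3-dione | COc1cccc(CCC2CC(=O)C(=Cc3ccc(O)cc3)C(=O)C2)c1 | intermediate
11 | 2-[(4-hydroxyphenyl)methyl]-5-[2-(3-methoxyphenyl)ethyl]cyclohexane-1,3-dione (diketo form drawn; cis/trans not defined, C2 enolises) | COc1cccc(CCC2CC(=O)C(Cc3ccc(O)cc3)C(=O)C2)c1 | intermediate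
12 | 2-[(4-hydroxyphenyl)methyl]-3-methoxy-5-[2-(3-methoxyphenyl)ethyl]cyclohex-2-en-1-one (racemic) | COC1=C(Cc2ccc(O)cc2)C(=O)CC(CCc2cccc(OC)c2)C1 | intermediate
13 | 2-[(4-hydroxyphenyl)methyl]-3-methoxy-5-[2-(3-methoxyphenyl)ethyl]phenol (IN0509; no stereocentre) | COc1cccc(CCc2cc(O)c(Cc3ccc(O)cc3)c(OC)c2)c1 | target

**Step count and risks**

Total step count: 4. Longest linear sequence: 4 steps (1 to 13).

Steps most likely to fail:

Step 1. The triketone may fold through the wrong terminus (the bridge CH2 attacking the acetyl carbonyl), hydroxide may cleave it by retro-Claisen attack before it cyclises, and proton transfer during the alkylation may lead to over-alkylation of the lateral position. Fallback: the same bond is made as C=C on a preformed ring B. Setting out from 2, heating with PPh3 in toluene should give (3-methoxybenzyl)triphenylphosphonium bromide F1. Its ylide (KOt-Bu, THF) and commercial 3,5-bis(benzyloxy)benzaldehyde should give, by Wittig reaction, 1,3-bis(benzyloxy)-5-[2-(3-methoxyphenyl)ethenyl]benzene F2 as an E/Z mixture. Hydrogenation (H2, Pd/C, EtOAc–EtOH) saturates the alkene, cleaves both benzyl ethers and comes back to the route at 7.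

Step 4. Acetal formation at the remaining carbonyl before dehydrogenation would methylate both oxygens, the electron-rich product may be iodinated on the ring, or the reaction may stall at the enol ether. Fallback: the two events are separated. Setting out from 11, MeOH, HC(OMe)3 and catalytic TsOH should give 12, which is isolated. LDA (2.2 equiv, THF, −78 °C) and PhSeCl should give 2-[(4-hydroxyphenyl)methyl]-3-methoxy-5-[2-(3-methoxyphenyl)ethyl]-6-(phenylselanyl)cyclohex-2-en-1-one F3 by kinetic α′-selenation. H2O2/pyridine at 0 °C should oxidise it to the selenoxide F4, whose syn-elimination gives the cross-conjugated dienone, which enolises and comes back to the route at 13.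

Step 3. The benzylidene dione may be trapped by a second molecule of dione in a Michael addition faster than it is reduced, and condensation of the electron-rich aldehyde may be slow. Fallback: the benzyl group is brought in at the alcohol oxidation level, without a reductant. Setting out from 8, heating with 4-hydroxybenzyl alcohol in water at 100 °C should generate 4-methylidenecyclohexa-2,5-dien-1-one F5 (the para-quinone methide) by loss of water. The dione adds to it through C2 in a conjugate addition that restores the phenol and comes back to the route at 11.

**Further compounds**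

F1 | step 1 | (3-methoxybenzyl)triphenylphosphonium bromide | COc1cccc(C[P+](c2ccccc2)(c2ccccc2)c2ccccc2)c1.[Br-]
F2 | step 1 | 1,3-bis(benzyloxy)-5-[2-(3-methoxyphenyl)ethenyl]benzene (E/Z mixture) | COc1cccc(C=Cc2cc(OCc3ccccc3)cc(OCc3ccccc3)c2)c1
F3 | step 4 | 2-[(4-hydroxyphenyl)methyl]-3-methoxy-5-[2-(3-methoxyphenyl)ethyl]-6-(phenylselanyl)cyclohex-2-en-1-one (racemic, diastereomer mixture) | COC1=C(Cc2ccc(O)cc2)C(=O)C([Se]c2ccccc2)C(CCc2cccc(OC)c2)C1
F4 | step 4 | 6-(benzeneseleninyl)-2-[(4-hydroxyphenyl)methyl]-3-methoxy-5-[2-(3-methoxyphenyl)ethyl]cyclohex-2-en-1-one (selenoxide of F3, not isolated) | COC1=C(Cc2ccc(O)cc2)C(=O)C([Se](=O)c2ccccc2)C(CCc2cccc(OC)c2)C1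
F5 | step 3 | 4-methylidenecyclohexa-2,5-dien-1-one | C=C1C=CC(=O)C=C1
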